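**Retrosynthetic overview**
- The target is the all-cis (2S,4R,6S) oxane. The benzyl ethers come off last, and the O1–C6 bond is cut to an acyclic 1,3,5-triol (benzylic SN1 etherification, C6 set under thermodynamic control).
- The C2 and C6 carbinols come from ketones reduced anti to the C4 hydroxyl by internal hydride delivery; both ketones are carried as 1,3-dithianes.
- The strategy rests on C3–C4–C5, a three-carbon unit with oxygen on its central carbon C4, flanked by the oxygen-bearing C2 and C6. Cutting C2–C3 and C5–C6 gives (R)-epichlorohydrin as a bis-electrophile between two acyl anion equivalents, the ring A alkyl dithiane and the ring B aryl dithiane.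
- The dithianes come from eugenol (benzylation, hydroboration–oxidation, oxidation, thioacetalisation) and from 5-hydroxyvanillin (benzylation, thioacetalisation).
- Ring order: the oxane is the only ring of the target and is closed in step 10; the two dithiane rings are temporary.

Key step: step 7

Remark: ring A is the 4-hydroxy-3-methoxyphenyl ring and ring B the 3,4-dihydroxy-5-methoxyphenyl ring. The oxane is numbered O1, C2 (carrying the ring A ethyl chain), C3, C4 (OH), C5, C6 (carrying ring B). In the target all three substituents are equatorial, which corresponds to an anti relation of both the C2–O and C6–O bonds to the C4 hydroxyl in the open chain.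

**Step 1**
Reactants: 1 eugenol
Product: 2 4-allyl-1-(benzyloxy)-2-methoxybenzene
Conditions: BnBr, K2CO3, DMF, rt
Reagents that add atoms: benzyl bromide, BrCc1ccccc1
Why: Williamson etherification of the phenoxide with a reactive benzylic bromide, under a base too weak to move the allyl double bond into conjugation.

**Step 2**
Reactants: 2 4-allyl-1-(benzyloxy)-2-methoxybenzene
Product: 4 3-(4-benzyloxy-3-methoxyphenyl)propan-1-ol, via B-alkyl-9-BBN adduct 3 (not isolated)
Conditions: 9-BBN (9-borabicyclo[3.3.1]nonane), THF, 0 °C → rt; then aq. NaOH, H2O2, 0 °C → rt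
Reagents that add atoms: hydrogen peroxide, OO; 9-borabicyclo[3.3.1]nonane, B1C2CCCC1CCC2 (its boron is held only in intermediate 3)
Why: Brown hydroboration–oxidation, in which the bulky borane places boron on the terminal carbon and alkaline peroxide exchanges boron for oxygen, should give the primary alcohol only.

**Step 3**
Reactants: 4 3-(4-benzyloxy-3-methoxyphenyl)propan-1-ol
Product: 5 3-(4-benzyloxy-3-methoxyphenyl)propanal
Conditions: TEMPO (10 mol %), PhI(OAc)2, CH2Cl2, rt
Reagents that add atoms: none
Why: Oxoammonium-mediated (TEMPO/PhI(OAc)2) alcohol oxidation stops at the aldehyde and leaves the benzyl ether and the electron-rich arene alone.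

**Step 4**
Reactants: 5 3-(4-benzyloxy-3-methoxyphenyl)propanal; 6 propane-1,3-dithiol
Product: 7 2-[2-(4-benzyloxy-3-methoxyphenyl)ethyl]-1,3-dithiane
Conditions: BF3·OEt2 (0.2 equiv), CH2Cl2, 0 °C → rt
Reagents that add atoms: none
Why: Lewis acid-catalysed dithioacetalisation, driven by formation of the six-membered dithiane, installs the Corey–Seebach acyl anion precursor for C2.

**Step 5**
Reactants: 8 3,4-dihydroxy-5-methoxybenzaldehyde
Product: 9 3,4-bis(benzyloxy)-5-methoxybenzaldehyde
Conditions: BnBr (2.4 equiv), K2CO3, DMF, 60 °C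
Reagents that add atoms: benzyl bromide, BrCc1ccccc1
Why: Twofold Williamson etherification of the catechol, whose phenoxides are both alkylated readily under carbonate conditions.

**Step 6**
Reactants: 9 3,4-bis(benzyloxy)-5-methoxybenzaldehyde; 6 propane-1,3-dithiol
Product: 10 2-[3,4-bis(benzyloxy)-5-methoxyphenyl]-1,3-dithiane
Conditions: BF3·OEt2 (0.2 equiv), CH2Cl2, 0 °C → rt
Reagents that add atoms: none
Why: Lewis acid-catalysed dithioacetalisation of the aryl aldehyde, run cold with a catalytic charge of BF3·OEt2 so that the benzyl ethers are not cleaved.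

**Step 7**
Reactants: 7 2-[2-(4-benzyloxy-3-methoxyphenyl)ethyl]-1,3-dithiane; 11 (R)-epichlorohydrin; 10 2-[3,4-bis(benzyloxy)-5-methoxyphenyl]-1,3-dithiane
Product: 16 (2R)-1-{2-[3,4-bis(benzyloxy)-5-methoxyphenyl]-1,3-dithian-2-yl}-3-{2-[2-(4-benzyloxy-3-methoxyphenyl)ethyl]-1,3-dithian-2-yl}propan-2-ol, via 2-lithio ring A dithiane 12 (not isolated), via chlorohydrin lithium alkoxide 13 (not isolated), via terminal epoxide 14 (not isolated), via 2-lithio ring B dithiane 15 (not isolated)
Conditions: 7, t-BuLi, THF/HMPA (9:1), −78 °C; 11, −78 → 0 °C; then 15 (from 10, n-BuLi, THF, −78 → −30 °C) by cannula, −78 °C → rt; aq. NH4Cl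
Reagents that add atoms: none
Why: Lithiated dithiane 12 opens the oxirane of 11 at its CH2 by SN2 to give alkoxide 13, which on warming expels chloride in a 3-exo-tet Williamson closure to the new terminal epoxide 14; the stabilised aryl dithiane anion 15 then opens 14 at its CH2, so C2–C3 and C5–C6 are both made in one flask. The closest known reaction type is the three-component linchpin coupling of two different 2-lithio-1,3-dithianes (Corey–Seebach umpolung) with epichlorohydrin through an intermediate terminal epoxide. No ring of the target is closed; the only ring formed is the transient oxirane of 14, which is consumed in the same flask. No new stereocentre is created, because the carbinol carbon of 11 becomes C4 with none of its four bonds broken, so the (R)-linchpin with ring A added first and ring B second should give the (R)-carbinol required. The step needs both anions to attack the unsubstituted epoxide carbon and not C–Cl or the substituted carbon; the low temperature, lithium activation of the oxirane and the bulk of the dithianyl anions favour this, and 15 is added only after closure to 14 is complete. Fast metalation of 7 at −78 °C with t-BuLi/HMPA should outpace deprotonation at the benzyl ether CH2.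

**Step 8**
Reactants: 16 (2R)-1-{2-[3,4-bis(benzyloxy)-5-methoxyphenyl]-1,3-dithian-2-yl}-3-{2-[2-(4-benzyloxy-3-methoxyphenyl)ethyl]-1,3-dithian-2-yl}propan-2-ol
Product: 17 (3R)-1-[3,4-bis(benzyloxy)-5-methoxyphenyl]-7-(4-benzyloxy-3-methoxyphenyl)-3-hydroxyheptane-1,5-dione
Conditions: Hg(ClO4)2·3H2O, CaCO3, THF/H2O (5:1), 0 °C
Reagents that add atoms: water, O
Why: Metal-assisted dithioacetal hydrolysis, in which thiophilic divalent mercury activates both dithianes towards water, with CaCO3 buffering the acid set free so that the β-hydroxy ketones neither dehydrate nor undergo retro-aldol cleavage.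

**Step 9**
Reactants: 17 (3R)-1-[3,4-bis(benzyloxy)-5-methoxyphenyl]-7-(4-benzyloxy-3-methoxyphenyl)-3-hydroxyheptane-1,5-dione
Product: 18 (1S,3R,5S)-1-[3,4-bis(benzyloxy)-5-methoxyphenyl]-7-(4-benzyloxy-3-methoxyphenyl)heptane-1,3,5-triol
Conditions: Me4NBH(OAc)3 (excess), MeCN/AcOH (1:1), −30 °C → rt; aq. KNaC4H4O6 (potassium sodium tartrate)
Reagents that add atoms: none
Why: Evans–Saksena reduction, in which the C4 hydroxyl exchanges onto boron and delivers hydride internally through a chair-like six-membered transition state, should set the C2 carbinol (S) anti to C4; C6 is reduced in the same way, and any C6 epimer is harmless because C6 is reset in step 10.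

**Step 10**
Reactants: 18 (1S,3R,5S)-1-[3,4-bis(benzyloxy)-5-methoxyphenyl]-7-(4-benzyloxy-3-methoxyphenyl)heptane-1,3,5-triol
Product: 19 (2S,4R,6S)-6-[3,4-bis(benzyloxy)-5-methoxyphenyl]-2-[2-(4-benzyloxy-3-methoxyphenyl)ethyl]oxan-4-ol
Conditions: TsOH·H2O (10 mol %), CH2Cl2 (0.02 M), 0 °C → rt
Reagents that add atoms: none
Why: Acid-catalysed dehydrative SN1 etherification, in which the benzylic C6 cation stabilised by the para benzyloxy group of ring B is captured by the C2 hydroxyl in a six-membered closure with the C2–O bond retained; the benzylic ether can re-ionise, so C6 should settle as (S) in the chair with all three substituents equatorial.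

**Step 11**
Reactants: 19 (2S,4R,6S)-6-[3,4-bis(benzyloxy)-5-methoxyphenyl]-2-[2-(4-benzyloxy-3-methoxyphenyl)ethyl]oxan-4-ol
Product: 20 (2S,4R,6S)-6-(3,4-dihydroxy-5-methoxyphenyl)-2-[2-(4-hydroxy-3-methoxyphenyl)ethyl]oxan-4-ol
Conditions: H2 (1 atm), Pd/C (10 wt % Pd), EtOAc/EtOH, rt
Reagents that add atoms: none
Why: Catalytic hydrogenolysis of the three aryl benzyl ethers, which in a neutral solvent should be much faster than cleavage of the benzylic C6–O bond of the oxane.

**Compound list**
1 | eugenol (4-allyl-2-methoxyphenol) | C=CCc1ccc(O)c(OC)c1 | starting material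
2 | 4-allyl-1-(benzyloxy)-2-methoxybenzene | C=CCc1ccc(OCc2ccccc2)c(OC)c1 | intermediate
3 | B-[3-(4-benzyloxy-3-methoxyphenyl)propyl]-9-borabicyclo[3.3.1]nonane (in-flask species) | COc1cc(CCCB2C3CCCC2CCC3)ccc1OCc1ccccc1 | intermediate
4 | 3-(4-benzyloxy-3-methoxyphenyl)propan-1-ol | COc1cc(CCCO)ccc1OCc1ccccc1 | intermediate
5 | 3-(4-benzyloxy-3-methoxyphenyl)propanal | COc1cc(CCC=O)ccc1OCc1ccccc1 | intermediate
6 | propane-1,3-dithiol | SCCCS | starting material
7 | 2-[2-(4-benzyloxy-3-methoxyphenyl)ethyl]-1,3-dithiane | COc1cc(CCC2SCCCS2)ccc1OCc1ccccc1 | intermediate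
8 | 3,4-dihydroxy-5-methoxybenzaldehyde (5-hydroxyvanillin) | COc1cc(C=O)cc(O)c1O | starting material
9 | 3,4-bis(benzyloxy)-5-methoxybenzaldehyde | COc1cc(C=O)cc(OCc2ccccc2)c1OCc1ccccc1 | intermediate
10 | 2-[3,4-bis(benzyloxy)-5-methoxyphenyl]-1,3-dithiane | COc1cc(C2SCCCS2)cc(OCc2ccccc2)c1OCc1ccccc1 | intermediate
11 | (R)-epichlorohydrin | ClC[C@H]1CO1 | starting material
12 | 2-[2-(4-benzyloxy-3-methoxyphenyl)ethyl]-2-lithio-1,3-dithiane (in-flask species) | COc1cc(CCC2([Li])SCCCS2)ccc1OCc1ccccc1 | intermediate
13 | lithium (2R)-1-chloro-3-{2-[2-(4-benzyloxy-3-methoxyphenyl)ethyl]-1,3-dithian-2-yl}propan-2-olate (in-flask species) | COc1cc(CCC2(C[C@@H]([O-])CCl)SCCCS2)ccc1OCc1ccccc1.[Li+] | intermediate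
14 | 2-[2-(4-benzyloxy-3-methoxyphenyl)ethyl]-2-{[(2R)-oxiran-2-yl]methyl}-1,3-dithiane (in-flask species) | COc1cc(CCC2(C[C@@H]3CO3)SCCCS2)ccc1OCc1ccccc1 | intermediate
15 | 2-[3,4-bis(benzyloxy)-5-methoxyphenyl]-2-lithio-1,3-dithiane (in-flask species) | COc1cc(C2([Li])SCCCS2)cc(OCc2ccccc2)c1OCc1ccccc1 | intermediate
16 | (2R)-1-{2-[3,4-bis(benzyloxy)-5-methoxyphenyl]-1,3-dithian-2-yl}-3-{2-[2-(4-benzyloxy-3-methoxyphenyl)ethyl]-1,3-dithian-2-yl}propan-2-ol | COc1cc(CCC2(SCCCS2)C[C@@H](O)CC3(SCCCS3)c4cc(OCc5ccccc5)c(OCc6ccccc6)c(OC)c4)ccc1OCc7ccccc7 | intermediate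
17 | (3R)-1-[3,4-bis(benzyloxy)-5-methoxyphenyl]-7-(4-benzyloxy-3-methoxyphenyl)-3-hydroxyheptane-1,5-dione | COc1cc(CCC(=O)C[C@@H](O)CC(=O)c2cc(OCc3ccccc3)c(OCc4ccccc4)c(OC)c2)ccc1OCc5ccccc5 | intermediate
18 | (1S,3R,5S)-1-[3,4-bis(benzyloxy)-5-methoxyphenyl]-7-(4-benzyloxy-3-methoxyphenyl)heptane-1,3,5-triol | COc1cc(CC[C@H](O)C[C@@H](O)C[C@H](O)c2cc(OCc3ccccc3)c(OCc4ccccc4)c(OC)c2)ccc1OCc5ccccc5 | intermediate
19 | (2S,4R,6S)-6-[3,4-bis(benzyloxy)-5-methoxyphenyl]-2-[2-(4-benzyloxy-3-methoxyphenyl)ethyl]oxan-4-ol | COc1cc(CC[C@H]2C[C@@H](O)C[C@@H](c3cc(OCc4ccccc4)c(OCc5ccccc5)c(OC)c3)O2)ccc1OCc1ccccc1 | intermediate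
20 | (2S,4R,6S)-6-(3,4-dihydroxy-5-methoxyphenyl)-2-[2-(4-hydroxy-3-methoxyphenyl)ethyl]oxan-4-ol | COc1cc(CC[C@H]2C[C@@H](O)C[C@@H](c3cc(O)c(O)c(OC)c3)O2)ccc1O | target

**Step count and risks**
Total step count: 11. Longest linear sequence: 9 steps (steps 1, 2, 3, 4, 7, 8, 9, 10, 11, from eugenol).

Steps most likely to fail:

Step 7. The metalation of the alkyl dithiane may be incomplete or may compete with deprotonation at the benzyl ether CH2. The first anion may displace chloride directly instead of opening the oxirane, which would erode the enantiopurity of C4. The second anion may also meet chlorohydrin alkoxide that has not yet closed to the epoxide. The fallback inverts the order of the two bond formations and runs them in two flasks. It sets out from 10 and comes back to the route at 16. Dithiane 10 is metalated with n-BuLi in THF (−78 → −30 °C, no HMPA) to give 15, which is treated at −78 °C with (S)-epichlorohydrin (ClC[C@@H]1CO1). The resulting lithium (2S)-1-chloro-3-{2-[3,4-bis(benzyloxy)-5-methoxyphenyl]-1,3-dithian-2-yl}propan-2-olate F1 closes on warming to 2-[3,4-bis(benzyloxy)-5-methoxyphenyl]-2-{[(2S)-oxiran-2-yl]methyl}-1,3-dithiane F2, which is isolated, purified and checked for enantiopurity. Lithiated dithiane 12, made from 7 as in step 7, then opens F2 at its CH2 to give 16. Because the two CH2 groups of the linchpin exchange roles, the (S)-enantiomer of epichlorohydrin is needed here to reach the same (R)-carbinol.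

Step 9. After the first hydride delivery the C4 oxygen is bound in a borate, and the electron-rich aryl ketone is a poor hydride acceptor, so the second reduction may stall and leave partly reduced material. The fallback sets out from 17 and comes back at 19, passing over step 10. A limited charge of Me4NBH(OAc)3 in MeCN/AcOH at −40 °C should reduce only the more electrophilic dialkyl ketone, anti to C4, to give (3R,5S)-1-[3,4-bis(benzyloxy)-5-methoxyphenyl]-7-(4-benzyloxy-3-methoxyphenyl)-3,5-dihydroxyheptan-1-one F3. Reductive etherification of F3 (Et3SiH, BF3·OEt2, CH2Cl2, −78 → −30 °C) then proceeds through the cyclic aryl oxocarbenium ion; axial hydride delivery sets C6 cis to C2 under kinetic control and gives 19.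

Step 10. The benzylic cation may lose a C5 proton (E1) to a styrene whose allylic C4 hydroxyl can then ionise, with loss of the C4 stereocentre. It may also be captured by ring A of a second molecule (Friedel–Crafts), or the equilibration at C6 may stay incomplete. The fallback exchanges the order of ring closure and deprotection. It sets out from 18 and comes back at 20. Hydrogenolysis of 18 (H2, Pd/C, EtOAc/EtOH, rt) gives (1S,3R,5S)-1-(3,4-dihydroxy-5-methoxyphenyl)-7-(4-hydroxy-3-methoxyphenyl)heptane-1,3,5-triol F4. The free para hydroxyl of ring B then lets the benzylic alcohol ionise under much milder acid (pyridinium p-toluenesulfonate, MeCN, rt) to a para-quinone methide. The C2 hydroxyl adds to it reversibly (1,6-oxa-Michael addition), which should give the all-equatorial oxane 20 directly.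

**Further compounds**
F1 | step 7 | lithium (2S)-1-chloro-3-{2-[3,4-bis(benzyloxy)-5-methoxyphenyl]-1,3-dithian-2-yl}propan-2-olate | COc1cc(C2(C[C@H]([O-])CCl)SCCCS2)cc(OCc2ccccc2)c1OCc1ccccc1.[Li+]
F2 | step 7 | 2-[3,4-bis(benzyloxy)-5-methoxyphenyl]-2-{[(2S)-oxiran-2-yl]methyl}-1,3-dithiane | COc1cc(C2(C[C@H]3CO3)SCCCS2)cc(OCc2ccccc2)c1OCc1ccccc1
F3 | step 9 | (3R,5S)-1-[3,4-bis(benzyloxy)-5-methoxyphenyl]-7-(4-benzyloxy-3-methoxyphenyl)-3,5-dihydroxyheptan-1-one | COc1cc(CC[C@H](O)C[C@@H](O)CC(=O)c2cc(OCc3ccccc3)c(OCc3ccccc3)c(OC)c2)ccc1OCc1ccccc1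
F4 | step 10 | (1S,3R,5S)-1-(3,4-dihydroxy-5-methoxyphenyl)-7-(4-hydroxy-3-methoxyphenyl)heptane-1,3,5-triol | COc1cc(CC[C@H](O)C[C@@H](O)C[C@H](O)c2cc(O)c(O)c(OC)c2)ccc1O
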